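The plan cuts the C2–C3 bond of the N-methoxy-4-pyridone (ring A: N1, C2, C3, C4, C4a, C8a). C2 stands at the carboxamide oxidation level and is bound to N1. C3 is the α-carbon of the C4 ketone. The bond can therefore be made by a Camps-type intramolecular aldol condensation with N1–OMe already in place. In one operation this forms C2–C3, closes and aromatises ring A, and gives waltherione H directly. The precursor is a cyclohexene (ring B) whose C4a=C8a alkene carries a methoxyacetyl ketone and an N-methoxyacetamido group cis to each other. C5 (S) and C8 (R) are set beforehand by asymmetric conjugate addition and proline-catalysed α-oxygenation.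

Key step: step 8

Remarks on the chemistry
- Target numbering (N1, C2 to C8a) is used for late compounds. The descriptors (5S,8R) correspond to a cis relationship between the side chain and the C8 methoxy group, and to (3S,6R) in the cyclohexene precursor.
- Assumption: both antipodes of TaniaPhos are available. The one whose established sense of induction with linear alkylmagnesium bromides leads to the S ketone is used.
- The C8 oxygen is introduced on the simple ketone, before the 1,3-diketone exists. A 2-(methoxyacetyl) ketone would offer two competing γ-sites (ring CH2 and CH2OMe) to an enolate oxidation, and it would give no control over the cis relationship.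
- The acyl group is delivered from an N-acylbenzotriazole rather than the acid chloride, to avoid O-acylation.
- The ring closure uses a non-nucleophilic lithium amide. Nucleophilic bases would cleave the activated N-acetyl group, and equilibrating bases could epimerise C8.
- The 1,3-diketone is drawn as its ring enol, because the C2 centre of the keto form is configurationally labile.

Step 1
Reactants: 1 (5-bromopentyl)benzene; 2 cyclohex-2-en-1-one
Product: 5 (S)-3-(5-phenylpentyl)cyclohexan-1-one, via 5-phenylpentylmagnesium bromide 3 (not isolated), via bromomagnesium enolate 4 (not isolated)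
Conditions: 1, Mg, Et2O, reflux; then 2, CuCl (5 mol %), TaniaPhos (6 mol %), Et2O, 0 °C; 1 M HCl
Reagents that add atoms: none
Why: Copper-catalysed asymmetric conjugate addition of a linear primary Grignard reagent to a cyclic enone is established with ferrocenyl bisphosphine ligands, and the chiral copper complex selects the enone face so that C3 (later C5) is formed as S.

Step 2
Reactants: 5 (S)-3-(5-phenylpentyl)cyclohexan-1-one
Product: 7 (2R,5S)-2-hydroxy-5-(5-phenylpentyl)cyclohexan-1-one, via anilinooxy ketone 6 (not isolated)
Conditions: PhNO (slow addition), L-proline (20 mol %), DMF, 0 °C; aqueous work-up; H2 (1 atm), Pd/C, MeOH, rt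
Reagents that add atoms: nitrosobenzene, O=Nc1ccccc1
Why: The proline-catalysed α-aminoxylation (O-selective nitroso aldol reaction) should run through the less hindered enamine pointing away from the side chain, L-proline delivering oxygen to the face that gives the R centre, which on the S ketone is also the stereoelectronically preferred axial attack (matched case, cis product), and hydrogenolysis then cleaves only the weak N–O bond.

Step 3
Reactants: 7 (2R,5S)-2-hydroxy-5-(5-phenylpentyl)cyclohexan-1-one
Product: 8 (2R,5S)-2-methoxy-5-(5-phenylpentyl)cyclohexan-1-one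
Conditions: Me3OBF4, 1,8-bis(dimethylamino)naphthalene, 4 Å MS, CH2Cl2, 0 °C → rt
Reagents that add atoms: trimethyloxonium tetrafluoroborate, C[O+](C)C.F[B-](F)(F)F
Why: O-Methylation by an oxonium salt with a hindered, non-nucleophilic proton scavenger proceeds without enolate formation, so the epimerisable α-centre and the α-ketol unit should be carried through unchanged.

Step 4
Reactants: 9 methoxyacetyl chloride
Product: 10 1-(methoxyacetyl)-1H-benzotriazole
Conditions: 1H-benzotriazole, Et3N, CH2Cl2, 0 °C → rt
Reagents that add atoms: 1H-benzotriazole, c1ccc2[nH]nnc2c1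
Why: Simple N-acylation of benzotriazole by an acid chloride gives a storable acyl donor that transfers its acyl group to enolate carbon.

Step 5
Reactants: 8 (2R,5S)-2-methoxy-5-(5-phenylpentyl)cyclohexan-1-one; 10 1-(methoxyacetyl)-1H-benzotriazole
Product: 12 (3S,6R)-6-methoxy-2-(methoxyacetyl)-3-(5-phenylpentyl)cyclohexan-1-one (ring enol form), via lithium enolate 11 (not isolated)
Conditions: LiN(iPr)2 (1.1 equiv), THF, −78 °C; 10, −78 → −30 °C; AcOH
Reagents that add atoms: none
Why: Kinetic lithium amide deprotonation of 2-alkoxycyclohexanones favours the CH2 side, here reinforced because the cis isomer (side chain equatorial, OMe axial) holds its methoxy-bearing C–H equatorial and badly aligned with the carbonyl π system, and N-acylbenzotriazoles are C-selective acyl donors for lithium enolates (crossed Claisen-type acylation), the new centre being lost on enolisation.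

Step 6
Reactants: 12 (3S,6R)-6-methoxy-2-(methoxyacetyl)-3-(5-phenylpentyl)cyclohexan-1-one
Product: 13 (3S,6R)-6-methoxy-2-(methoxyacetyl)-3-(5-phenylpentyl)cyclohex-1-en-1-yl trifluoromethanesulfonate
Conditions: Tf2O (1.05 equiv), iPr2NEt, CH2Cl2, −78 °C
Reagents that add atoms: trifluoromethanesulfonic anhydride, O=S(=O)(OS(=O)(=O)C(F)(F)F)C(F)(F)F
Why: O-Sulfonylation of the 1,3-diketone (vinylogous acyl triflate formation) should take the ring oxygen, because six-membered 2-acyl ketones enolise with the double bond inside the ring and the exocyclic enol triflate would press its substituents against the C3 side chain (allylic 1,3-strain), while no stereocentre is touched.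

Step 7
Reactants: 13 (3S,6R)-6-methoxy-2-(methoxyacetyl)-3-(5-phenylpentyl)cyclohex-1-en-1-yl trifluoromethanesulfonate; 14 N-methoxyacetamide
Product: 15 N-methoxy-N-[(3S,6R)-6-methoxy-2-(methoxyacetyl)-3-(5-phenylpentyl)cyclohex-1-en-1-yl]acetamide
Conditions: Pd2(dba)3 (2.5 mol %), Xantphos (7.5 mol %), Cs2CO3, 1,4-dioxane, 50 °C
Reagents that add atoms: none
Why: Palladium-catalysed amidation of an enol triflate (Buchwald–Hartwig type, wide-bite-angle bisphosphine) joins nitrogen to C1 with the ring alkene retained, and because C1 is also the β-carbon of an enone the caesium salt of the acidic, α-effect N-methoxy amide can reach the same product by uncatalysed addition–elimination.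

Step 8
Reactants: 15 N-methoxy-N-[(3S,6R)-6-methoxy-2-(methoxyacetyl)-3-(5-phenylpentyl)cyclohex-1-en-1-yl]acetamide
Product: 17 waltherione H, via lithium carbinolamide alkoxide 16 (not isolated)
Conditions: LiN(SiMe3)2 (1.3 equiv), THF, −78 → 0 °C; AcOH, rt
Reagents that add atoms: none
Why: Proposed new method: LiN(SiMe3)2 removes a proton from the methoxyacetyl CH2 (future C3), the lithium enolate adds through carbon to the acetamide carbonyl (future C2) to give alkoxide 16, and the acid quench removes water across C2–C3 so that the aromatic N-methoxy-4-pyridone results. The closest known reaction type is the Camps synthesis of 4-quinolones from N-acyl-2-aminoaryl ketones; new here are the non-aromatic enamide backbone and the alkoxy group on nitrogen, which weakens amide resonance, raises the electrophilicity of C2 and lets lithium bridge the alkoxide and the N1–OMe oxygen as in adducts of N-methoxy-N-methyl amides. Ring A closes in the 6-(enolendo)-exo-trig mode, and the C4a=C8a alkene holds both arms cis so that little entropy is lost. No stereocentre is formed; C5 and C8 are only carried through, and short exposure to a kinetic base at low temperature favours the α′-proton over the γ-proton at C8. The selectivity required is attack of the ketone enolate on the amide (4-pyridone) rather than of the amide enolate on the ketone (2-pyridone), and it is secured by the greater acidity of the α-alkoxy ketone CH2, by chelation of lithium between the C4 oxygen and the ether oxygen, and by the crowded, conjugated C4 carbonyl being the poorer acceptor. If 16 should open at C2–N1, the N-methoxy enaminone and the acetyl ketone so formed recondense at the same atoms under the acid quench, so both paths end in 17, whereas nucleophilic bases such as hydroxide are avoided because they would strip the activated N-acetyl group.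

Compound list
1 | (5-bromopentyl)benzene | BrCCCCCc1ccccc1 | starting material
2 | cyclohex-2-en-1-one | O=C1C=CCCC1 | starting material
3 | 5-phenylpentylmagnesium bromide | Br[Mg]CCCCCc1ccccc1 | intermediate
4 | bromomagnesium enolate of (S)-3-(5-phenylpentyl)cyclohexanone (C1=C2 enolate) | Br[Mg]OC1=C[C@@H](CCCCCc2ccccc2)CCC1 | intermediate
5 | (S)-3-(5-phenylpentyl)cyclohexan-1-one | O=C1C[C@@H](CCCCCc2ccccc2)CCC1 | intermediate
6 | (2R,5S)-2-(anilinooxy)-5-(5-phenylpentyl)cyclohexan-1-one | O=C1C[C@@H](CCCCCc2ccccc2)CC[C@H]1ONc1ccccc1 | intermediate
7 | (2R,5S)-2-hydroxy-5-(5-phenylpentyl)cyclohexan-1-one | O=C1C[C@@H](CCCCCc2ccccc2)CC[C@H]1O | intermediate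
8 | (2R,5S)-2-methoxy-5-(5-phenylpentyl)cyclohexan-1-one | O=C1C[C@@H](CCCCCc2ccccc2)CC[C@H]1OC | intermediate
9 | methoxyacetyl chloride | COCC(Cl)=O | starting material
10 | 1-(methoxyacetyl)-1H-benzotriazole | COCC(=O)n1nnc2ccccc21 | intermediate
11 | lithium enolate of 8 (double bond towards the side-chain-bearing carbon) | [Li]OC1=C[C@@H](CCCCCc2ccccc2)CC[C@H]1OC | intermediate
12 | (3S,6R)-6-methoxy-2-(methoxyacetyl)-3-(5-phenylpentyl)cyclohexan-1-one, ring enol form | COCC(=O)C1=C(O)[C@H](OC)CC[C@@H]1CCCCCc1ccccc1 | intermediate
13 | (3S,6R)-6-methoxy-2-(methoxyacetyl)-3-(5-phenylpentyl)cyclohex-1-en-1-yl trifluoromethanesulfonate | COCC(=O)C1=C(OS(=O)(=O)C(F)(F)F)[C@H](OC)CC[C@@H]1CCCCCc1ccccc1 | intermediate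
14 | N-methoxyacetamide | CC(=O)NOC | starting material
15 | N-methoxy-N-[(3S,6R)-6-methoxy-2-(methoxyacetyl)-3-(5-phenylpentyl)cyclohex-1-en-1-yl]acetamide | COCC(=O)C1=C(N(OC)C(C)=O)[C@H](OC)CC[C@@H]1CCCCCc1ccccc1 | intermediate
16 | lithium (5S,8R)-1,3,8-trimethoxy-2-methyl-4-oxo-5-(5-phenylpentyl)-1,2,3,4,5,6,7,8-octahydroquinolin-2-olate (C2 and C3 undefined, both lost on dehydration) | [Li]OC1(C)N(OC)C2=C(C(=O)C1OC)[C@@H](CCCCCc1ccccc1)CC[C@H]2OC | intermediate
17 | waltherione H, (5S,8R)-1,3,8-trimethoxy-2-methyl-5-(5-phenylpentyl)-5,6,7,8-tetrahydroquinolin-4(1H)-one | COc1c(C)n(OC)c2c(c1=O)[C@@H](CCCCCc1ccccc1)CC[C@H]2OC | target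

Total step count: 8
Longest linear sequence: 7 (steps 1, 2, 3, 5, 6, 7, 8; step 4 is a side branch)

Steps most likely to fail

1. Step 8 (the labelled step).
What may go wrong:
- transfer of the activated N-acetyl group to the base or to traces of hydroxide before the C–C bond forms;
- deprotonation of the acetamide methyl followed by closure onto C4;
- base-induced loss of formaldehyde from N–OMe;
- erosion of C8 by γ-deprotonation.

The fallback uses known chemistry and closes ring A at nitrogen instead of carbon. It sets out from 12 and returns at 17. Excess LiN(iPr)2 converts 12 into its dianion, formed at the less substituted CH2OMe terminus. The dianion is acetylated with N-methoxy-N-methylacetamide to the triketone 1-[(3R,6S)-2-hydroxy-3-methoxy-6-(5-phenylpentyl)cyclohex-1-en-1-yl]-2-methoxybutane-1,3-dione F1. TsOH in warm toluene cyclodehydrates it to the 4-pyranone (5S,8R)-3,8-dimethoxy-2-methyl-5-(5-phenylpentyl)-5,6,7,8-tetrahydro-4H-chromen-4-one F2. Heating F2 with MeONH2·HCl in pyridine/EtOH exchanges the ring oxygen for N–OMe by ring opening and reclosure, the standard pyranone-to-pyridone conversion, and gives 17.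

2. Step 7.
What may go wrong:
- slow C–N bond formation at a tetrasubstituted carbon flanked on both sides;
- reaction of the hydroxamate through oxygen;
- attack at sulfur with return of the diketone;
- premature ring closure, or epimerisation at the methoxy-bearing carbon under carbonate at elevated temperature.

The fallback brings in a small neutral nucleophile first and the acyl group afterwards. It sets out from 13 and returns at 15. O-Methylhydroxylamine (from its hydrochloride and Et3N, THF, 0 °C) adds to C1 and expels triflate without a metal. This gives the N-methoxy enaminone 2-methoxy-1-[(3R,6S)-3-methoxy-2-(methoxyamino)-6-(5-phenylpentyl)cyclohex-1-en-1-yl]ethan-1-one F3. N-Acetylation (Ac2O, DMAP, Et3N, CH2Cl2, under reversible acyl transfer so that the N-acyl isomer can accumulate) gives 15.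

3. Step 6.
What may go wrong: sulfonylation of the side-chain oxygen instead of the ring oxygen, which would later place nitrogen on the wrong carbon.

The fallback fixes nitrogen on the ring carbonyl while that is the only carbonyl present. It sets out from 8 and returns at 15. Enolate 11 is trapped with methoxyacetaldehyde (aldol addition, −78 °C) to give (3S,6R)-2-(1-hydroxy-2-methoxyethyl)-6-methoxy-3-(5-phenylpentyl)cyclohexan-1-one F4. MeONH2·HCl in pyridine converts the ketone into (3S,6R)-2-(1-hydroxy-2-methoxyethyl)-6-methoxy-3-(5-phenylpentyl)cyclohexan-1-one O-methyl oxime F5. Dess–Martin periodinane oxidises the carbinol to 2-methoxy-1-[(3R,6S)-3-methoxy-2-(methoxyimino)-6-(5-phenylpentyl)cyclohexyl]ethan-1-one F6, the imine tautomer of F3. F6 is acetylated on nitrogen as above to give 15.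

Further compounds
F1 | step 8 | 1-[(3R,6S)-2-hydroxy-3-methoxy-6-(5-phenylpentyl)cyclohex-1-en-1-yl]-2-methoxybutane-1,3-dione (labile centre between the carbonyls undefined) | CC(=O)C(OC)C(=O)C1=C(O)[C@H](OC)CC[C@@H]1CCCCCc1ccccc1
F2 | step 8 | (5S,8R)-3,8-dimethoxy-2-methyl-5-(5-phenylpentyl)-5,6,7,8-tetrahydro-4H-chromen-4-one | COc1c(C)oc2c(c1=O)[C@@H](CCCCCc1ccccc1)CC[C@H]2OC
F3 | step 7 | 2-methoxy-1-[(3R,6S)-3-methoxy-2-(methoxyamino)-6-(5-phenylpentyl)cyclohex-1-en-1-yl]ethan-1-one | COCC(=O)C1=C(NOC)[C@H](OC)CC[C@@H]1CCCCCc1ccccc1
F4 | step 6 | (3S,6R)-2-(1-hydroxy-2-methoxyethyl)-6-methoxy-3-(5-phenylpentyl)cyclohexan-1-one (two new centres undefined, both erased later) | COCC(O)C1C(=O)[C@H](OC)CC[C@@H]1CCCCCc1ccccc1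
F5 | step 6 | (3S,6R)-2-(1-hydroxy-2-methoxyethyl)-6-methoxy-3-(5-phenylpentyl)cyclohexan-1-one O-methyl oxime | COCC(O)C1C(=NOC)[C@H](OC)CC[C@@H]1CCCCCc1ccccc1
F6 | step 6 | 2-methoxy-1-[(3R,6S)-3-methoxy-2-(methoxyimino)-6-(5-phenylpentyl)cyclohexyl]ethan-1-one | COCC(=O)C1C(=NOC)[C@H](OC)CC[C@@H]1CCCCCc1ccccc1
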